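(The runs were computed on assumed constants; the scatter is artificial.)

in all of them: starting material 0.25 M; free catalyst 0.28 mol%; added ligand 0.88 mM

|  | second substrate | remark | time |
|---|---|---|---|
| epsilon | 2 equiv | the very flask that is asked about, followed so far |  |
| flask | 2.00 equiv |  | 8.0 d |

epsilon run (percent of the starting material charged)

| time / h | target / % |
|---|---|
| 1.50 | 9 |
| 4.00 | 16 |
| 8.00 | 31 |
| 12.0 | 41 |
| 20.0 | 55 |
| 25.0 | 60 |

(each reading ± 1.5 percentage points)

* time, not beyond 8.0 d, at which the flask holds most target
* the amount of target, in percent of the starting material charged, at that time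
* earliest time at which at least nineteen twentieths of that best amount are there, in d
* latest time at which they still are, in d

- steps that have been proposed: starting material + free catalyst <-> catalyst intermediate A; catalyst intermediate A -> free catalyst + target; second substrate + free catalyst <-> catalyst intermediate B; catalyst intermediate B -> free catalyst + second product; target -> over-reaction product A; free catalyst + added ligand <-> idle complex; target -> over-reaction product B

Per hour, as a share of the starting material charged, the epsilon run opens at 0.0464 h⁻¹; that is what its 31 % at 8.00 h gives if I treat the making of target as pseudo-first-order. Between 20.0 h and 25.0 h its net gain is 0.0100 h⁻¹, slower by a factor 4.64.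

Two things share that slowing. At the midpoint, 22.5 h, the same constant puts the making at 0.0163 h⁻¹, down by a factor 2.84 as starting material runs down. That is faster than the net gain, by a factor 1.63, so I read the gap of 0.00634 h⁻¹ as target being lost. Divided by the 57.5 % of target present there, it gives 0.0110 h⁻¹, the loss constant: the share of the target present that goes per hour. It rests on a gap of 5 percentage points between two readings, each good to 1.5 points, so it is rough.

As the making falls and the loss grows, the net gain reaches zero where they cross. With these constants I put that crossing at 1.69 d, with 63.9 % of target.

The forecast says 1.7 d (range 1.3 d to 2.5 d) and 66 % (61 % to 73 %), above my amount, with the window from 1.2 d to 2.4 d, and adds “The loss constant is poorly defined”.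

The flask gives 67.9 % at 1.78 d, with the window from 1.26 d to 2.44 d.

    starting material + free catalyst ⇌ catalyst intermediate A (K = 6.40 M⁻¹, k = 1000 M⁻¹ h⁻¹)
    catalyst intermediate A → free catalyst + target (k = 330 h⁻¹)
    second substrate + free catalyst ⇌ catalyst intermediate B (K = 67.0 M⁻¹, k = 600 M⁻¹ h⁻¹)
    catalyst intermediate B → free catalyst + second product (k = 24.0 h⁻¹)
    target → over-reaction product A (k = 3.80 × 10⁻⁵ h⁻¹)
    free catalyst + added ligand ⇌ idle complex (K = 17000 M⁻¹, k = 280 M⁻¹ h⁻¹)
    target → over-reaction product B (k = 0.0100 h⁻¹)

From 47.1 % of target at 4.00 d, with 0.225 % of starting material left, the loss constant predicts 16.4 % at 8.00 d; this flask holds 18.1 %. The neighbouring flask, with 3.40 equiv of second substrate, peaks at 60.7 % and holds 20.3 % at 8.00 d. Counted as pure loss at that constant, its fall from peak to that amount takes 4.15 d, fewer than the 5.01 d counted the same way for this flask, whose peak in fact stands 6.22 d before its last state.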